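**Strategy.** Everything rests on the C2–C3 bond of the chromanone ring C. The feature exploited is that C2 carries both the ring oxygen O1 and the electron-rich ring B, so that as an ArO–CH2–Ar' methylene its C–H bonds are the most hydridic in the molecule, while C3 lies alpha to the C4 ketone and can be a rhodium keto-carbenoid carbon. One enantioselective intramolecular C–H insertion therefore closes ring C and sets the only stereocenter (C2, S) from an achiral precursor: the silyl-protected 2-(diazoacetyl)aryl ether of the complete prenyl-chromene benzyl alcohol, made by Mitsunobu union of two phenolic fragments and diazo transfer.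

Key step: step 8

Remark on the chemistry (assumption): the route is written for the Rh2(PTTL)4 enantiomer that favours insertion into the pro-S benzylic hydrogen of 16; a pilot run should show which one this is.

Remark on the chemistry (assumption): compounds 1, 2, 4, 6, 9, 10, 13 and 14 are taken as commercial (14 may instead be made fresh from methanesulfonyl chloride and NaN3).

Step 1
Reactants: 1 5-bromo-2,4-dihydroxybenzaldehyde; 2 3-methylbut-2-enal (prenal)
Product: 3 8-bromo-5-hydroxy-2,2-dimethyl-2H-chromene-6-carbaldehyde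
Conditions: ethylenediammonium diacetate (20 mol %), xylene, reflux, Dean–Stark
Reagents that add atoms: 2 3-methylbut-2-enal, CC(C)=CC=O
Why: Knoevenagel-type condensation at C3 of the resorcinol (the only free nucleophilic carbon, C5 being brominated) followed by 6π-oxa-electrocyclization through the non-chelated 4-oxygen should give the angular 2,2-dimethylchromene and leave the chelated hydroxyl next to the aldehyde (chromenylation of a resorcinol with an enal).

Step 2
Reactants: 3 8-bromo-5-hydroxy-2,2-dimethyl-2H-chromene-6-carbaldehyde; 4 4,4,5,5-tetramethyl-2-(3-methylbut-2-en-1-yl)-1,3,2-dioxaborolane (prenylboronic acid pinacol ester)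
Product: 5 5-hydroxy-2,2-dimethyl-8-(3-methylbut-2-en-1-yl)-2H-chromene-6-carbaldehyde
Conditions: (IPent)PdCl2(3-chloropyridine) (IPent = 1,3-bis[2,6-di(pentan-3-yl)phenyl]imidazol-2-ylidene, 2 mol %), 5 M aq KOH (4 equiv), THF, 70 °C
Reagents that add atoms: 4 prenylboronic acid pinacol ester, CC(C)=CCB1OC(C)(C)C(C)(C)O1
Why: Suzuki–Miyaura allyl–aryl coupling in which the bulky N-heterocyclic carbene on palladium directs reductive elimination to the unsubstituted alpha carbon of the prenyl-palladium intermediate, which should give the linear prenyl arene, while the phenoxide form of the salicylaldehyde resists hydroxide.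

Step 3
Reactants: 5 5-hydroxy-2,2-dimethyl-8-(3-methylbut-2-en-1-yl)-2H-chromene-6-carbaldehyde; 6 triisopropylsilyl trifluoromethanesulfonate
Product: 7 2,2-dimethyl-8-(3-methylbut-2-en-1-yl)-5-[(triisopropylsilyl)oxy]-2H-chromene-6-carbaldehyde
Conditions: 6 (1.3 equiv), 2,6-lutidine, CH2Cl2, 0 °C to rt
Reagents that add atoms: 6 triisopropylsilyl trifluoromethanesulfonate, CC(C)[Si](OS(=O)(=O)C(F)(F)F)(C(C)C)C(C)C
Why: O-silylation with the silyl triflate is strong enough to break the hydrogen bond of the hindered chelated phenol, and the bulky triisopropylsilyl ether should resist migration and base in the following steps.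

Step 4
Reactants: 7 2,2-dimethyl-8-(3-methylbut-2-en-1-yl)-5-[(triisopropylsilyl)oxy]-2H-chromene-6-carbaldehyde
Product: 8 {2,2-dimethyl-8-(3-methylbut-2-en-1-yl)-5-[(triisopropylsilyl)oxy]-2H-chromen-6-yl}methanol
Conditions: i-Bu2AlH (1.2 equiv), CH2Cl2, −78 °C; aq potassium sodium tartrate (KNaC4H4O6) work-up
Reagents that add atoms: none
Why: Hydride reduction of the aldehyde by i-Bu2AlH at low temperature gives a non-nucleophilic aluminium alkoxide, which should prevent transfer of the ortho silyl group to the new benzylic oxygen.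

Step 5
Reactants: 9 1-(2,4,6-trihydroxyphenyl)ethan-1-one (phloroacetophenone); 10 chlorotriisopropylsilane
Product: 11 1-{2-hydroxy-4,6-bis[(triisopropylsilyl)oxy]phenyl}ethan-1-one
Conditions: 10 (2.1 equiv), imidazole (4.5 equiv), DMF, 0 °C to rt
Reagents that add atoms: 10 chlorotriisopropylsilane, CC(C)[Si](Cl)(C(C)C)C(C)C
Why: Selective silylation should take the para hydroxyl and one ortho hydroxyl and stop there, because the last ortho hydroxyl is locked in a hydrogen bond to the acetyl carbonyl.

Step 6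
Reactants: 8 {2,2-dimethyl-8-(3-methylbut-2-en-1-yl)-5-[(triisopropylsilyl)oxy]-2H-chromen-6-yl}methanol; 11 1-{2-hydroxy-4,6-bis[(triisopropylsilyl)oxy]phenyl}ethan-1-one
Product: 12 1-{2-({2,2-dimethyl-8-(3-methylbut-2-en-1-yl)-5-[(triisopropylsilyl)oxy]-2H-chromen-6-yl}methoxy)-4,6-bis[(triisopropylsilyl)oxy]phenyl}ethan-1-one
Conditions: PPh3 (1.5 equiv), DIAD (1.5 equiv), THF, 0 °C to rt
Reagents that add atoms: none
Why: Mitsunobu etherification of the acidic chelated phenol with the primary benzylic alcohol runs under neutral conditions, which should leave all three aryl silyl ethers in place.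

Step 7
Reactants: 12 the aryl benzyl ether methyl ketone; 13 2,2,2-trifluoroethyl trifluoroacetate; 14 methanesulfonyl azide
Product: 16 2-diazo-1-{2-({2,2-dimethyl-8-(3-methylbut-2-en-1-yl)-5-[(triisopropylsilyl)oxy]-2H-chromen-6-yl}methoxy)-4,6-bis[(triisopropylsilyl)oxy]phenyl}ethan-1-one, via trifluoroacetyl diketone 15 (not isolated)
Conditions: LiN(SiMe3)2 (1.1 equiv), THF, −78 °C; 13 (1.2 equiv), −78 °C; dilute HCl wash, crude 15 used at once; then 14 (1.5 equiv), Et3N (1.5 equiv), H2O (1 equiv), MeCN, rt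
Reagents that add atoms: 14 methanesulfonyl azide, CS(=O)(=O)N=[N+]=[N-] (the two diazo nitrogens of 16); 13 2,2,2-trifluoroethyl trifluoroacetate, O=C(OCC(F)(F)F)C(F)(F)F (the trifluoroacetyl group of 15 only)
Why: Detrifluoroacetylative diazo transfer (Danheiser procedure): the kinetic lithium enolate is C-trifluoroacetylated, and the activated diketone should accept the diazo group from the sulfonyl azide under mild amine conditions with loss of the trifluoroacetyl group as the N-mesyl amide.

Step 8
Reactants: 16 the diazoketone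
Product: 17 (2S)-2-{2,2-dimethyl-8-(3-methylbut-2-en-1-yl)-5-[(triisopropylsilyl)oxy]-2H-chromen-6-yl}-5,7-bis[(triisopropylsilyl)oxy]-2,3-dihydro-4H-chromen-4-one
Conditions: chiral Rh2(PTTL)4 (dirhodium tetrakis[N-phthaloyl-tert-leucinate], 1 mol %) of the sense that gives (2S)-17, CH2Cl2, 4 Å molecular sieves, 0 °C, 16 added over 4 h by syringe pump (final 0.005 M)
Reagents that add atoms: none
Why: The chiral dirhodium tetracarboxylate expels N2 from 16 to give an electrophilic rhodium keto-carbenoid whose carbon (future C3) inserts, in a concerted hydride-transfer-like three-centre transition state, into one benzylic C–H bond of the ArO–CH2–Ar' group (future C2), with retention at that carbon. The closest known reaction type is the dirhodium-catalysed intramolecular C–H insertion of 2-alkoxyaryl diazoketones alpha to the ether oxygen, which gives chroman-4-ones, together with the enantioselective insertions into benzylic ether C–H bonds achieved with phthalimido-amino-acid carboxylate catalysts. Ring C is closed as a six-membered ring by 1,6-C–H insertion; no 1,5 alternative exists because position 5 from the carbenoid carbon is the ether oxygen. C2 is set by catalyst control: the two benzylic hydrogens are enantiotopic, and the chiral pocket of the four PTTL ligands must select the pro-S hydrogen, whose replacement by C3 gives the 2S configuration. The step needs insertion to outrun oxonium-ylide formation with [1,2]-benzyl shift, O–H insertion and cyclopropanation; the ether oxygen is a poor ylide donor because it is conjugated to the acyl-substituted ring A, the targeted C–H bond is alpha to oxygen and benzylic to the electron-rich ring B, all phenols carry a silyl group that offers no C–H bond alpha to oxygen near the carbenoid, and slow addition at high dilution should suppress intermolecular attack on the chromene and prenyl alkenes.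

Step 9
Reactants: 17 the tris-silyl (2S)-flavanone
Product: 18 (2S)-5,7-dihydroxy-2-[5-hydroxy-2,2-dimethyl-8-(3-methylbut-2-en-1-yl)-2H-chromen-6-yl]-2,3-dihydro-4H-chromen-4-one
Conditions: HF·pyridine, pyridine, THF, 0 °C to rt; pH 7 phosphate buffer quench
Reagents that add atoms: none
Why: Fluoride cleavage of the three aryl Si–O bonds in a weakly acidic medium generates no free phenoxide, so retro-oxa-Michael opening of ring C should not occur and the C2 configuration should be kept, while the prenyl and chromene alkenes are inert to these conditions (global desilylation).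

**Compound list**

1 | 5-bromo-2,4-dihydroxybenzaldehyde | O=Cc1cc(Br)c(O)cc1O | starting material
2 | 3-methylbut-2-enal (prenal) | CC(C)=CC=O | starting material
3 | 8-bromo-5-hydroxy-2,2-dimethyl-2H-chromene-6-carbaldehyde | O=Cc1cc(Br)c2OC(C)(C)C=Cc2c1O | intermediate
4 | 4,4,5,5-tetramethyl-2-(3-methylbut-2-en-1-yl)-1,3,2-dioxaborolane | CC(C)=CCB1OC(C)(C)C(C)(C)O1 | starting material
5 | 5-hydroxy-2,2-dimethyl-8-(3-methylbut-2-en-1-yl)-2H-chromene-6-carbaldehyde | O=Cc1cc(CC=C(C)C)c2OC(C)(C)C=Cc2c1O | intermediate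
6 | triisopropylsilyl trifluoromethanesulfonate | CC(C)[Si](OS(=O)(=O)C(F)(F)F)(C(C)C)C(C)C | starting material
7 | 2,2-dimethyl-8-(3-methylbut-2-en-1-yl)-5-[(triisopropylsilyl)oxy]-2H-chromene-6-carbaldehyde | O=Cc1cc(CC=C(C)C)c2OC(C)(C)C=Cc2c1O[Si](C(C)C)(C(C)C)C(C)C | intermediate
8 | {2,2-dimethyl-8-(3-methylbut-2-en-1-yl)-5-[(triisopropylsilyl)oxy]-2H-chromen-6-yl}methanol | OCc1cc(CC=C(C)C)c2OC(C)(C)C=Cc2c1O[Si](C(C)C)(C(C)C)C(C)C | intermediate
9 | 1-(2,4,6-trihydroxyphenyl)ethan-1-one (phloroacetophenone) | CC(=O)c1c(O)cc(O)cc1O | starting material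
10 | chlorotriisopropylsilane | CC(C)[Si](Cl)(C(C)C)C(C)C | starting material
11 | 1-{2-hydroxy-4,6-bis[(triisopropylsilyl)oxy]phenyl}ethan-1-one | CC(=O)c1c(O)cc(O[Si](C(C)C)(C(C)C)C(C)C)cc1O[Si](C(C)C)(C(C)C)C(C)C | intermediate
12 | 1-{2-({2,2-dimethyl-8-(3-methylbut-2-en-1-yl)-5-[(triisopropylsilyl)oxy]-2H-chromen-6-yl}methoxy)-4,6-bis[(triisopropylsilyl)oxy]phenyl}ethan-1-one | CC(=O)c1c(OCc2cc(CC=C(C)C)c3OC(C)(C)C=Cc3c2O[Si](C(C)C)(C(C)C)C(C)C)cc(O[Si](C(C)C)(C(C)C)C(C)C)cc1O[Si](C(C)C)(C(C)C)C(C)C | intermediate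
13 | 2,2,2-trifluoroethyl trifluoroacetate | O=C(OCC(F)(F)F)C(F)(F)F | starting material
14 | methanesulfonyl azide | CS(=O)(=O)N=[N+]=[N-] | starting material
15 | 1-{2-({2,2-dimethyl-8-(3-methylbut-2-en-1-yl)-5-[(triisopropylsilyl)oxy]-2H-chromen-6-yl}methoxy)-4,6-bis[(triisopropylsilyl)oxy]phenyl}-4,4,4-trifluorobutane-1,3-dione | O=C(CC(=O)C(F)(F)F)c1c(OCc2cc(CC=C(C)C)c3OC(C)(C)C=Cc3c2O[Si](C(C)C)(C(C)C)C(C)C)cc(O[Si](C(C)C)(C(C)C)C(C)C)cc1O[Si](C(C)C)(C(C)C)C(C)C | intermediate (not isolated)
16 | 2-diazo-1-{2-({2,2-dimethyl-8-(3-methylbut-2-en-1-yl)-5-[(triisopropylsilyl)oxy]-2H-chromen-6-yl}methoxy)-4,6-bis[(triisopropylsilyl)oxy]phenyl}ethan-1-one | [N-]=[N+]=CC(=O)c1c(OCc2cc(CC=C(C)C)c3OC(C)(C)C=Cc3c2O[Si](C(C)C)(C(C)C)C(C)C)cc(O[Si](C(C)C)(C(C)C)C(C)C)cc1O[Si](C(C)C)(C(C)C)C(C)C | intermediate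
17 | (2S)-2-{2,2-dimethyl-8-(3-methylbut-2-en-1-yl)-5-[(triisopropylsilyl)oxy]-2H-chromen-6-yl}-5,7-bis[(triisopropylsilyl)oxy]-2,3-dihydro-4H-chromen-4-one | CC(C)=CCc1cc([C@@H]2CC(=O)c3c(O[Si](C(C)C)(C(C)C)C(C)C)cc(O[Si](C(C)C)(C(C)C)C(C)C)cc3O2)c(O[Si](C(C)C)(C(C)C)C(C)C)c2c1OC(C)(C)C=C2 | intermediate
18 | (2S)-5,7-dihydroxy-2-[5-hydroxy-2,2-dimethyl-8-(3-methylbut-2-en-1-yl)-2H-chromen-6-yl]-2,3-dihydro-4H-chromen-4-one | CC(C)=CCc1cc([C@@H]2CC(=O)c3c(O)cc(O)cc3O2)c(O)c2c1OC(C)(C)C=C2 | target

**Step count and risks**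

Total step count: 9. Longest linear sequence: 8 steps (steps 1, 2, 3, 4, 6, 7, 8, 9); step 5 is a one-step branch.

Steps most likely to fail:

1. Step 8. The carbenoid may be diverted to an oxonium ylide at the ether oxygen, followed by [1,2]-shift of the electron-rich benzyl group, which closes a five-membered ring instead of ring C. The catalyst may also discriminate the two enantiotopic benzylic hydrogens poorly. The fallback abandons the carbenoid, sets out from 7 and 11, and comes back at 17. Ketone 11 is converted with LiN(SiMe3)2 (2.2 equiv, THF, −78 °C) into its phenoxide–enolate dianion and added to aldehyde 7, which should give the racemic aldol 3-{2,2-dimethyl-8-(3-methylbut-2-en-1-yl)-5-[(triisopropylsilyl)oxy]-2H-chromen-6-yl}-3-hydroxy-1-{2-hydroxy-4,6-bis[(triisopropylsilyl)oxy]phenyl}propan-1-one F1. Intramolecular Mitsunobu etherification (PPh3, DIAD, THF, 0 °C) should then close ring C through the O1–C2 bond to the racemic tris-silyl flavanone F2. Asymmetric transfer hydrogenation under kinetic resolution (RuCl(p-cymene)[(R,R)-TsDPEN], HCO2H/Et3N, EtOAc, rt, stopped just past half conversion) is expected to reduce the (2R)-ketone, with hydride delivered anti to the 2-aryl group, to the cis-(2R,4R)-flavan-4-ol F3. The unreacted (2S)-ketone is separated by chromatography and is compound 17.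

2. Step 7. The ortho silyl group may migrate from the aryl oxygen to the lithium enolate oxygen, and C-trifluoroacetylation of the twisted, di-ortho-substituted acetophenone may stay incomplete. The fallback avoids any enolate, sets out from 12 and comes back at 16. Condensation of 12 with N,N-dimethylformamide dimethyl acetal (toluene, 100 °C) should give the enaminone (E)-3-(dimethylamino)-1-{2-({2,2-dimethyl-8-(3-methylbut-2-en-1-yl)-5-[(triisopropylsilyl)oxy]-2H-chromen-6-yl}methoxy)-4,6-bis[(triisopropylsilyl)oxy]phenyl}prop-2-en-1-one F4. Treatment of F4 with 4-methylbenzenesulfonyl azide (MeCN, rt to 50 °C) should give 16 by cycloaddition to the enamine double bond and cycloreversion of the triazoline, with loss of the N-sulfonyl formamidine.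

3. Step 2. The prenyl-palladium intermediate may undergo allyl transposition, so that reductive elimination at the gamma carbon gives the reverse-prenyl isomer, and oxidative addition into the electron-rich bromophenoxide may be slow. The fallback protects first and couples without base, sets out from 3 and comes back at 7. Silylation of 3 (triisopropylsilyl trifluoromethanesulfonate, 2,6-lutidine, CH2Cl2) should give 8-bromo-2,2-dimethyl-5-[(triisopropylsilyl)oxy]-2H-chromene-6-carbaldehyde F5. Stille coupling of F5 with tributyl(3-methylbut-2-en-1-yl)stannane (Pd(PPh3)4, a zerovalent palladium catalyst, DMF, 90 °C) should then deliver 7 directly.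

**Further compounds**

F1 | step 8 | 3-{2,2-dimethyl-8-(3-methylbut-2-en-1-yl)-5-[(triisopropylsilyl)oxy]-2H-chromen-6-yl}-3-hydroxy-1-{2-hydroxy-4,6-bis[(triisopropylsilyl)oxy]phenyl}propan-1-one (racemic) | OC(CC(=O)c1c(O)cc(O[Si](C(C)C)(C(C)C)C(C)C)cc1O[Si](C(C)C)(C(C)C)C(C)C)c1cc(CC=C(C)C)c2OC(C)(C)C=Cc2c1O[Si](C(C)C)(C(C)C)C(C)C
F2 | step 8 | racemic 2-{2,2-dimethyl-8-(3-methylbut-2-en-1-yl)-5-[(triisopropylsilyl)oxy]-2H-chromen-6-yl}-5,7-bis[(triisopropylsilyl)oxy]-2,3-dihydro-4H-chromen-4-one | CC(C)=CCc1cc(C2CC(=O)c3c(O[Si](C(C)C)(C(C)C)C(C)C)cc(O[Si](C(C)C)(C(C)C)C(C)C)cc3O2)c(O[Si](C(C)C)(C(C)C)C(C)C)c2c1OC(C)(C)C=C2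
F3 | step 8 | (2R,4R)-2-{2,2-dimethyl-8-(3-methylbut-2-en-1-yl)-5-[(triisopropylsilyl)oxy]-2H-chromen-6-yl}-5,7-bis[(triisopropylsilyl)oxy]-3,4-dihydro-2H-chromen-4-ol | CC(C)=CCc1cc([C@H]2C[C@@H](O)c3c(O[Si](C(C)C)(C(C)C)C(C)C)cc(O[Si](C(C)C)(C(C)C)C(C)C)cc3O2)c(O[Si](C(C)C)(C(C)C)C(C)C)c2c1OC(C)(C)C=C2
F4 | step 7 | (E)-3-(dimethylamino)-1-{2-({2,2-dimethyl-8-(3-methylbut-2-en-1-yl)-5-[(triisopropylsilyl)oxy]-2H-chromen-6-yl}methoxy)-4,6-bis[(triisopropylsilyl)oxy]phenyl}prop-2-en-1-one | CN(C)/C=C/C(=O)c1c(OCc2cc(CC=C(C)C)c3OC(C)(C)C=Cc3c2O[Si](C(C)C)(C(C)C)C(C)C)cc(O[Si](C(C)C)(C(C)C)C(C)C)cc1O[Si](C(C)C)(C(C)C)C(C)C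
F5 | step 2 | 8-bromo-2,2-dimethyl-5-[(triisopropylsilyl)oxy]-2H-chromene-6-carbaldehyde | O=Cc1cc(Br)c2OC(C)(C)C=Cc2c1O[Si](C(C)C)(C(C)C)C(C)C
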